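## Retrosynthetic overview

1. Target ⇒ its tris-silyl ether (global desilylation last) ⇒ the E-isomer of that ether (E→Z photoisomerization sets the alkene geometry).
2. Exocyclic C3=C bond ⇒ aldol addition/dehydration between the lithium enolate of (S)-β-(4-silyloxy-3-methoxybenzyl)-γ-butyrolactone and bis-silylated 5-hydroxyvanillin (key C–C bond).
3. (S)-Lactone ⇒ Evans alkylation of an N-(3-arylpropanoyl)-(R)-4-benzyloxazolidinone with tert-butyl bromoacetate (sets C4), LiBH4 cleavage, acid lactonization.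
4. Rings: both benzene rings are bought; the γ-butyrolactone is the only ring built (step 5), before the fragment coupling.

Assumption: the target is read as (3Z,4S) (aryl cis to the lactone C=O), and 3-(4-hydroxy-3-methoxyphenyl)propanoic acid and 3,4-dihydroxy-5-methoxybenzaldehyde are taken as stocked catalogue chemicals.

## Route

Step 1
Reactants: 1 3-(4-hydroxy-3-methoxyphenyl)propanoic acid
Product: 3 3-[3-methoxy-4-(triisopropylsilyloxy)phenyl]propanoic acid, via bis-silylated acid 2 (not isolated)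
Conditions: TIPSCl (2.3 equiv), imidazole (5 equiv), DMF, rt; then 1 M aq. HCl/THF, rt
Reagents that add atoms: triisopropylsilyl chloride, CC(C)[Si](Cl)(C(C)C)C(C)C
Why: Imidazole-promoted silylation of both OH groups followed by selective hydrolysis of the much more labile silyl ester leaves the robust aryl TIPS ether (phenol protection); no stereocenter is involved.

Step 2
Reactants: 3 3-[3-methoxy-4-(triisopropylsilyloxy)phenyl]propanoic acid; 4 (4R)-4-benzyl-1,3-oxazolidin-2-one
Product: 6 (4R)-4-benzyl-3-{3-[3-methoxy-4-(triisopropylsilyloxy)phenyl]propanoyl}-1,3-oxazolidin-2-one, via mixed pivalic anhydride 5 (not isolated)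
Conditions: PivCl (1.1 equiv), Et3N (2.5 equiv), THF, −20 °C; then LiCl (1.1 equiv), 4, −20 °C → rt
Reagents that add atoms: none
Why: N-acylation of the auxiliary by the mixed anhydride, which reacts at its unhindered acyl carbon (LiCl/Et3N activates the oxazolidinone N–H), installs the Evans auxiliary under mild conditions that the aryl silyl ether tolerates.

Step 3
Reactants: 6 (4R)-4-benzyl-3-{3-[3-methoxy-4-(triisopropylsilyloxy)phenyl]propanoyl}-1,3-oxazolidin-2-one; 7 tert-butyl bromoacetate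
Product: 9 tert-butyl (3S)-4-[(4R)-4-benzyl-2-oxo-1,3-oxazolidin-3-yl]-3-{[3-methoxy-4-(triisopropylsilyloxy)phenyl]methyl}-4-oxobutanoate, via sodium Z-enolate 8 (not isolated)
Conditions: NaN(SiMe3)2 (1.1 equiv), THF, −78 °C, 45 min; then 7 (1.5 equiv), −78 → −40 °C
Reagents that add atoms: none
Why: Evans asymmetric enolate alkylation, in which the chelated sodium Z-enolate is attacked by the bromoacetate on the face opposite the benzyl group of the (R)-auxiliary, sets the new center as S (dr typically ≥ 95:5, minor diastereomer removed by chromatography).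

Step 4
Reactants: 9 tert-butyl (3S)-4-[(4R)-4-benzyl-2-oxo-1,3-oxazolidin-3-yl]-3-{[3-methoxy-4-(triisopropylsilyloxy)phenyl]methyl}-4-oxobutanoate
Product: 10 tert-butyl (3S)-3-(hydroxymethyl)-4-[3-methoxy-4-(triisopropylsilyloxy)phenyl]butanoate
Conditions: LiBH4 (1.5 equiv), MeOH (1.1 equiv), THF, 0 °C
Reagents that add atoms: none
Why: Chemoselective reductive cleavage of the exocyclic imide carbonyl by LiBH4 (the tert-butyl ester is inert at 0 °C) gives the primary alcohol without touching the stereocenter and returns the auxiliary 4.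

Step 5
Reactants: 10 tert-butyl (3S)-3-(hydroxymethyl)-4-[3-methoxy-4-(triisopropylsilyloxy)phenyl]butanoate
Product: 12 (4S)-4-{[3-methoxy-4-(triisopropylsilyloxy)phenyl]methyl}oxolan-2-one, via hydroxy acid 11 (not isolated)
Conditions: TFA/CH2Cl2 (1:4), 0 °C → rt; NaHCO3 work-up
Reagents that add atoms: none
Why: Acidolysis of the tert-butyl ester (loss of isobutene) and spontaneous lactonization of the γ-hydroxy acid close the butyrolactone ring; the stereocenter is not involved and the aryl TIPS ether is stable to TFA.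

Step 6
Reactants: 13 3,4-dihydroxy-5-methoxybenzaldehyde
Product: 14 3,4-bis(tert-butyldimethylsilyloxy)-5-methoxybenzaldehyde
Conditions: TBSCl (2.5 equiv), imidazole (5 equiv), DMF, rt
Reagents that add atoms: tert-butyldimethylsilyl chloride, CC(C)(C)[Si](C)(C)Cl
Why: Standard silylation of both catechol OH groups gives a protection that survives the enolate chemistry and is later removed with fluoride without touching the alkene.

Step 7
Reactants: 12 (4S)-4-{[3-methoxy-4-(triisopropylsilyloxy)phenyl]methyl}oxolan-2-one; 14 3,4-bis(tert-butyldimethylsilyloxy)-5-methoxybenzaldehyde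
Product: 16 (3R,4S)-3-{[3,4-bis(tert-butyldimethylsilyloxy)-5-methoxyphenyl](hydroxy)methyl}-4-{[3-methoxy-4-(triisopropylsilyloxy)phenyl]methyl}oxolan-2-one (both carbinol epimers), via lithium enolate 15 (not isolated)
Conditions: LiN(iPr)2 (1.1 equiv), THF, −78 °C, 45 min; then 14 (1.2 equiv), −78 °C, 2 h; aq. NH4Cl at −78 °C
Reagents that add atoms: none
Why: Intermolecular lithium-enolate aldol addition, in which the aldehyde adds to the enolate face trans to the C4 benzyl group (3,4-trans, 3R); the carbinol configuration is left uncontrolled because both epimers converge in step 8.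

Step 8
Reactants: 16 (3R,4S)-3-{[3,4-bis(tert-butyldimethylsilyloxy)-5-methoxyphenyl](hydroxy)methyl}-4-{[3-methoxy-4-(triisopropylsilyloxy)phenyl]methyl}oxolan-2-one
Product: 18 (3E,4S)-3-{[3,4-bis(tert-butyldimethylsilyloxy)-5-methoxyphenyl]methylidene}-4-{[3-methoxy-4-(triisopropylsilyloxy)phenyl]methyl}oxolan-2-one, via mesylate 17 (not isolated)
Conditions: MsCl (1.5 equiv), Et3N (4 equiv), CH2Cl2, 0 °C; then DBU (2 equiv), 0 °C → rt, 1 h
Reagents that add atoms: none
Why: Mesylation and base-induced E1cB elimination through the lactone enolate give the thermodynamically preferred E-benzylidene lactone from both carbinol epimers (any Z-isomer formed is simply carried into step 9); C4–H is not acidic enough to be touched.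

Step 9
Reactants: 18 (3E,4S)-3-{[3,4-bis(tert-butyldimethylsilyloxy)-5-methoxyphenyl]methylidene}-4-{[3-methoxy-4-(triisopropylsilyloxy)phenyl]methyl}oxolan-2-one
Product: 19 (3Z,4S)-3-{[3,4-bis(tert-butyldimethylsilyloxy)-5-methoxyphenyl]methylidene}-4-{[3-methoxy-4-(triisopropylsilyloxy)phenyl]methyl}oxolan-2-one
Conditions: hν (350 nm lamps, Pyrex), degassed MeCN (5 mM), rt; SiO2 separation, recovered 18 re-irradiated
Reagents that add atoms: none
Why: Photochemical E→Z isomerization of the cinnamate-type chromophore, the usual entry to Z-benzylidene lactone lignans, gives a photostationary mixture from which the Z-isomer is separated and the E-isomer recycled; C4 is untouched and no free phenol is present.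

Step 10
Reactants: 19 (3Z,4S)-3-{[3,4-bis(tert-butyldimethylsilyloxy)-5-methoxyphenyl]methylidene}-4-{[3-methoxy-4-(triisopropylsilyloxy)phenyl]methyl}oxolan-2-one
Product: 20 (3Z,4S)-3-[(3,4-dihydroxy-5-methoxyphenyl)methylidene]-4-[(4-hydroxy-3-methoxyphenyl)methyl]oxolan-2-one
Conditions: Bu4NF (4 equiv), AcOH (4 equiv), THF, 0 °C → rt, dark, Ar
Reagents that add atoms: none
Why: Fluoride-mediated desilylation buffered with acetic acid cleaves all three aryl silyl ethers without building up free phenoxide, which avoids base-induced Z→E isomerization, lactone opening and catechol oxidation.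

## Compound list

1 | 3-(4-hydroxy-3-methoxyphenyl)propanoic acid | COc1cc(CCC(=O)O)ccc1O | starting material
2 | triisopropylsilyl 3-[3-methoxy-4-(triisopropylsilyloxy)phenyl]propanoate | COc1cc(CCC(=O)O[Si](C(C)C)(C(C)C)C(C)C)ccc1O[Si](C(C)C)(C(C)C)C(C)C | intermediate
3 | 3-[3-methoxy-4-(triisopropylsilyloxy)phenyl]propanoic acid | COc1cc(CCC(=O)O)ccc1O[Si](C(C)C)(C(C)C)C(C)C | intermediate
4 | (4R)-4-benzyl-1,3-oxazolidin-2-one | O=C1N[C@H](Cc2ccccc2)CO1 | starting material
5 | 2,2-dimethylpropanoic 3-[3-methoxy-4-(triisopropylsilyloxy)phenyl]propanoic anhydride | COc1cc(CCC(=O)OC(=O)C(C)(C)C)ccc1O[Si](C(C)C)(C(C)C)C(C)C | intermediate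
6 | (4R)-4-benzyl-3-{3-[3-methoxy-4-(triisopropylsilyloxy)phenyl]propanoyl}-1,3-oxazolidin-2-one | COc1cc(CCC(=O)N2[C@H](Cc3ccccc3)COC2=O)ccc1O[Si](C(C)C)(C(C)C)C(C)C | intermediate
7 | tert-butyl bromoacetate | CC(C)(C)OC(=O)CBr | starting material
8 | sodium (1Z)-1-[(4R)-4-benzyl-2-oxo-1,3-oxazolidin-3-yl]-3-[3-methoxy-4-(triisopropylsilyloxy)phenyl]prop-1-en-1-olate | COc1cc(C/C=C(\O[Na])N2[C@H](Cc3ccccc3)COC2=O)ccc1O[Si](C(C)C)(C(C)C)C(C)C | intermediate
9 | tert-butyl (3S)-4-[(4R)-4-benzyl-2-oxo-1,3-oxazolidin-3-yl]-3-{[3-methoxy-4-(triisopropylsilyloxy)phenyl]methyl}-4-oxobutanoate | COc1cc(C[C@@H](CC(=O)OC(C)(C)C)C(=O)N2[C@H](Cc3ccccc3)COC2=O)ccc1O[Si](C(C)C)(C(C)C)C(C)C | intermediate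
10 | tert-butyl (3S)-3-(hydroxymethyl)-4-[3-methoxy-4-(triisopropylsilyloxy)phenyl]butanoate | COc1cc(C[C@@H](CC(=O)OC(C)(C)C)CO)ccc1O[Si](C(C)C)(C(C)C)C(C)C | intermediate
11 | (3S)-3-(hydroxymethyl)-4-[3-methoxy-4-(triisopropylsilyloxy)phenyl]butanoic acid | COc1cc(C[C@@H](CC(=O)O)CO)ccc1O[Si](C(C)C)(C(C)C)C(C)C | intermediate
12 | (4S)-4-{[3-methoxy-4-(triisopropylsilyloxy)phenyl]methyl}oxolan-2-one | COc1cc(C[C@@H]2COC(=O)C2)ccc1O[Si](C(C)C)(C(C)C)C(C)C | intermediate
13 | 3,4-dihydroxy-5-methoxybenzaldehyde | COc1cc(C=O)cc(O)c1O | starting material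
14 | 3,4-bis(tert-butyldimethylsilyloxy)-5-methoxybenzaldehyde | COc1cc(C=O)cc(O[Si](C)(C)C(C)(C)C)c1O[Si](C)(C)C(C)(C)C | intermediate
15 | lithium (4S)-4-{[3-methoxy-4-(triisopropylsilyloxy)phenyl]methyl}-4,5-dihydrofuran-2-olate | COc1cc(C[C@@H]2COC(O[Li])=C2)ccc1O[Si](C(C)C)(C(C)C)C(C)C | intermediate
16 | (3R,4S)-3-{[3,4-bis(tert-butyldimethylsilyloxy)-5-methoxyphenyl](hydroxy)methyl}-4-{[3-methoxy-4-(triisopropylsilyloxy)phenyl]methyl}oxolan-2-one (both carbinol epimers) | COc1cc(C[C@@H]2COC(=O)[C@H]2C(O)c2cc(O[Si](C)(C)C(C)(C)C)c(O[Si](C)(C)C(C)(C)C)c(OC)c2)ccc1O[Si](C(C)C)(C(C)C)C(C)C | intermediate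
17 | [3,4-bis(tert-butyldimethylsilyloxy)-5-methoxyphenyl][(3R,4S)-4-{[3-methoxy-4-(triisopropylsilyloxy)phenyl]methyl}-2-oxooxolan-3-yl]methyl methanesulfonate (both epimers) | COc1cc(C[C@@H]2COC(=O)[C@H]2C(OS(C)(=O)=O)c2cc(O[Si](C)(C)C(C)(C)C)c(O[Si](C)(C)C(C)(C)C)c(OC)c2)ccc1O[Si](C(C)C)(C(C)C)C(C)C | intermediate
18 | (3E,4S)-3-{[3,4-bis(tert-butyldimethylsilyloxy)-5-methoxyphenyl]methylidene}-4-{[3-methoxy-4-(triisopropylsilyloxy)phenyl]methyl}oxolan-2-one | COc1cc(C[C@@H]2COC(=O)/C2=C/c2cc(O[Si](C)(C)C(C)(C)C)c(O[Si](C)(C)C(C)(C)C)c(OC)c2)ccc1O[Si](C(C)C)(C(C)C)C(C)C | intermediate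
19 | (3Z,4S)-3-{[3,4-bis(tert-butyldimethylsilyloxy)-5-methoxyphenyl]methylidene}-4-{[3-methoxy-4-(triisopropylsilyloxy)phenyl]methyl}oxolan-2-one | COc1cc(C[C@@H]2COC(=O)/C2=C\c2cc(O[Si](C)(C)C(C)(C)C)c(O[Si](C)(C)C(C)(C)C)c(OC)c2)ccc1O[Si](C(C)C)(C(C)C)C(C)C | intermediate
20 | (3Z,4S)-3-[(3,4-dihydroxy-5-methoxyphenyl)methylidene]-4-[(4-hydroxy-3-methoxyphenyl)methyl]oxolan-2-one | COc1cc(C[C@@H]2COC(=O)/C2=C\c2cc(O)c(O)c(OC)c2)ccc1O | target

## Step count and risks

Total steps: 10. Longest linear sequence: 9 steps (steps 1–5 and 7–10 from compound 1); step 6 is a one-step side branch.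

The three steps most likely to fail:

**Step 9 (photoisomerization).** The photostationary mixture may be poor in Z, or the chromophore may degrade. The fallback sets out from lactone 12 and uses a kinetically Z-selective Still–Gennari-type olefination instead of light. Lactone 12 is treated with LiN(iPr)2 and bis(2,2,2-trifluoroethyl) phosphorochloridate at −78 °C to give the enol phosphate (4S)-4-{[3-methoxy-4-(triisopropylsilyloxy)phenyl]methyl}-4,5-dihydrofuran-2-yl bis(2,2,2-trifluoroethyl) phosphate F3. A further two equivalents of LiN(iPr)2 induce the 1,3 O→C phosphorus migration to bis(2,2,2-trifluoroethyl) [(4R)-4-{[3-methoxy-4-(triisopropylsilyloxy)phenyl]methyl}-2-oxooxolan-3-yl]phosphonate F4. The 4R descriptor is only a CIP change caused by phosphorus; the spatial arrangement is that of 12. Deprotonation with KN(SiMe3)2/18-crown-6 in THF at −78 °C and addition of aldehyde 14 gives the Z-alkene directly, and the route is rejoined at compound 19.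

**Step 7 (aldol).** Retro-aldol or incomplete conversion may occur with the hindered, electron-rich aldehyde. The fallback sets out from lactone 12 and replaces the aldol/dehydration pair by a Horner–Wadsworth–Emmons olefination. LiN(iPr)2 and diethyl chlorophosphate at −78 °C give the enol phosphate diethyl (4S)-4-{[3-methoxy-4-(triisopropylsilyloxy)phenyl]methyl}-4,5-dihydrofuran-2-yl phosphate F1. Excess LiN(iPr)2 rearranges it (vinyl phosphate to phosphonate) to diethyl [(4R)-4-{[3-methoxy-4-(triisopropylsilyloxy)phenyl]methyl}-2-oxooxolan-3-yl]phosphonate F2, again with the same spatial arrangement as 12 and C3 epimers immaterial. NaH in THF and aldehyde 14 then give the E-alkene, and the route is rejoined at compound 18, bypassing 16 and 17.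

**Step 10 (global desilylation).** The free para-phenol may allow Z→E scrambling, or the catechol may oxidize. The fallback sets out from E-alkene 18 and inverts the order of the last two operations. Compound 18 is desilylated first (Bu4NF/AcOH, THF) to the configurationally safe E-triphenol (3E,4S)-3-[(3,4-dihydroxy-5-methoxyphenyl)methylidene]-4-[(4-hydroxy-3-methoxyphenyl)methyl]oxolan-2-one F5. F5 is then photoisomerized as the very last operation (350 nm, degassed MeOH, Ar), with reverse-phase separation of the isomers and recycling of F5. The route is rejoined at the target 20.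

## Further compounds

F1 | step 7 | diethyl (4S)-4-{[3-methoxy-4-(triisopropylsilyloxy)phenyl]methyl}-4,5-dihydrofuran-2-yl phosphate | COc1cc(C[C@@H]2COC(OP(=O)(OCC)OCC)=C2)ccc1O[Si](C(C)C)(C(C)C)C(C)C
F2 | step 7 | diethyl [(4R)-4-{[3-methoxy-4-(triisopropylsilyloxy)phenyl]methyl}-2-oxooxolan-3-yl]phosphonate (C3 epimers) | COc1cc(C[C@@H]2COC(=O)C2P(=O)(OCC)OCC)ccc1O[Si](C(C)C)(C(C)C)C(C)C
F3 | step 9 | (4S)-4-{[3-methoxy-4-(triisopropylsilyloxy)phenyl]methyl}-4,5-dihydrofuran-2-yl bis(2,2,2-trifluoroethyl) phosphate | COc1cc(C[C@@H]2COC(OP(=O)(OCC(F)(F)F)OCC(F)(F)F)=C2)ccc1O[Si](C(C)C)(C(C)C)C(C)C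
F4 | step 9 | bis(2,2,2-trifluoroethyl) [(4R)-4-{[3-methoxy-4-(triisopropylsilyloxy)phenyl]methyl}-2-oxooxolan-3-yl]phosphonate (C3 epimers) | COc1cc(C[C@@H]2COC(=O)C2P(=O)(OCC(F)(F)F)OCC(F)(F)F)ccc1O[Si](C(C)C)(C(C)C)C(C)C
F5 | step 10 | (3E,4S)-3-[(3,4-dihydroxy-5-methoxyphenyl)methylidene]-4-[(4-hydroxy-3-methoxyphenyl)methyl]oxolan-2-one | COc1cc(C[C@@H]2COC(=O)/C2=C/c2cc(O)c(O)c(OC)c2)ccc1O
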